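**Strategy**

The benzofuran-3(2H)-one ring (O1–C2–C3–C3a–C7a) places its C3 carbonyl on the quaternary spiro carbon C2, which also carries O1 and C8 of the kaempferol unit. This 1,2-relationship is cut at C2–C3 as an acyl-anion addition: a chiral triazolium carbene converts the aldehyde of a phloroglucinaldehyde O-vinyl ether into a Breslow intermediate that adds to the oxygen-bearing carbon of its own (Z)-trisubstituted enol ether, closing the five-membered ring and setting C2 in one operation. The precursor carries perbenzylated kaempferol (C8) on the α-carbon and a 4-(PMB-oxy)phenyl group on the β-carbon; the derived CH2 is later oxidised and, after debenzylation, captured by O7 as the hemiketal.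

Key step: step 8

Notation: "Bn4K-8-yl" = 3,5,7-tris(benzyloxy)-2-[4-(benzyloxy)phenyl]-4-oxo-4H-chromen-8-yl; PMB = 4-methoxybenzyl.
Assumption 1: the hemiketal carbon is configurationally labile (ring–chain tautomerism with the aryl ketone) and should settle in the (R) form of the target, whose OH is syn to and hydrogen-bonded with the C3 carbonyl.
Assumption 2: the sense of induction of the triazolium catalyst must be assigned on the first run; both antipodes of the aminoindanol-derived precatalyst are available and the one that delivers (S)-12 is used.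
Assumption 3: boronic acid 10 is taken as a catalogue compound.

**Route**

Step 1
Reactants: 1 kaempferol
Product: 2 3,5,7-tris(benzyloxy)-2-[4-(benzyloxy)phenyl]-4H-chromen-4-one
Conditions: BnBr (6 equiv), K2CO3, TBAI (cat.), DMF, 70 °C
Reagents that add atoms: benzyl bromide, BrCc1ccccc1
Why: Williamson etherification with excess benzyl bromide in warm DMF alkylates all four phenolic hydroxyls, the hydrogen-bonded 5-OH reacting last.

Step 2
Reactants: 2 3,5,7-tris(benzyloxy)-2-[4-(benzyloxy)phenyl]-4H-chromen-4-one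
Product: 3 3,5,7-tris(benzyloxy)-2-[4-(benzyloxy)phenyl]-8-iodo-4H-chromen-4-one
Conditions: NIS (1.1 equiv), TFA (10 mol%), MeCN/CH2Cl2, 0 °C to rt, dark
Reagents that add atoms: N-iodosuccinimide, O=C1CCC(=O)N1I
Why: Electrophilic aromatic iodination of a 5,7-di-O-alkylflavone without a free 5-OH should go to C8 (para to O5, ortho to O7 and O1) in preference to C6, which is flanked by two benzyloxy groups; the site is to be confirmed by NOE/HMBC.

Step 3
Reactants: 3 3,5,7-tris(benzyloxy)-2-[4-(benzyloxy)phenyl]-8-iodo-4H-chromen-4-one; 4 ethynyltrimethylsilane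
Product: 5 3,5,7-tris(benzyloxy)-2-[4-(benzyloxy)phenyl]-8-[(trimethylsilyl)ethynyl]-4H-chromen-4-one
Conditions: Pd(PPh3)2Cl2 (5 mol%), CuI (10 mol%), Et3N/THF, 60 °C
Reagents that add atoms: none
Why: Sonogashira coupling of the aryl iodide with the terminal alkyne installs the two-carbon unit at C8 under conditions that leave the pyranone and the benzyl ethers untouched.

Step 4
Reactants: 5 3,5,7-tris(benzyloxy)-2-[4-(benzyloxy)phenyl]-8-[(trimethylsilyl)ethynyl]-4H-chromen-4-one
Product: 6 3,5,7-tris(benzyloxy)-2-[4-(benzyloxy)phenyl]-8-(bromoethynyl)-4H-chromen-4-one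
Conditions: NBS (1.2 equiv), AgNO3 (10 mol%), acetone, rt, dark
Reagents that add atoms: N-bromosuccinimide, O=C1CCC(=O)N1Br
Why: Silver-catalysed halodesilylation converts the C–Si bond through a silver acetylide into the 1-bromoalkyne without a separate desilylation, and acid-free conditions should spare the deactivated A ring.

Step 5
Reactants: 7 2,4,6-trihydroxybenzaldehyde
Product: 8 2,4-bis(benzyloxy)-6-hydroxybenzaldehyde
Conditions: BnBr (2.1 equiv), K2CO3, DMF, rt
Reagents that add atoms: benzyl bromide, BrCc1ccccc1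
Why: Williamson etherification should stop after the 4-OH and one ortho-OH because the remaining ortho-hydroxyl is deactivated by its hydrogen bond to the formyl group.

Step 6
Reactants: 6 3,5,7-tris(benzyloxy)-2-[4-(benzyloxy)phenyl]-8-(bromoethynyl)-4H-chromen-4-one; 8 2,4-bis(benzyloxy)-6-hydroxybenzaldehyde
Product: 9 (Z)-2,4-bis(benzyloxy)-6-{[2-bromo-1-(Bn4K-8-yl)vinyl]oxy}benzaldehyde
Conditions: Cs2CO3 (1.5 equiv), DMF, 80 °C
Reagents that add atoms: none
Why: In this base-mediated hydrophenoxylation of a 1-bromoalkyne the phenoxide attacks the alkyne carbon remote from bromine (bromine stabilises the developing vinyl anion) and anti protonation places O and Br cis, giving the (Z)-2-bromovinyl aryl ether with oxygen on the flavonol-bearing carbon.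

Step 7
Reactants: 9 (Z)-2,4-bis(benzyloxy)-6-{[2-bromo-1-(Bn4K-8-yl)vinyl]oxy}benzaldehyde; 10 {4-[(4-methoxybenzyl)oxy]phenyl}boronic acid
Product: 11 (Z)-2,4-bis(benzyloxy)-6-{[2-{4-[(4-methoxybenzyl)oxy]phenyl}-1-(Bn4K-8-yl)vinyl]oxy}benzaldehyde
Conditions: Pd(PPh3)4 (5 mol%), K2CO3, 1,4-dioxane/H2O, 80 °C
Reagents that add atoms: none
Why: Suzuki–Miyaura coupling of the unhindered vinyl bromide proceeds with retention of alkene geometry and tolerates the aldehyde and the PMB ether, so the (Z)-β-aryl enol ether should result.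

Step 8
Reactants: 11 (Z)-2,4-bis(benzyloxy)-6-{[2-{4-[(4-methoxybenzyl)oxy]phenyl}-1-(Bn4K-8-yl)vinyl]oxy}benzaldehyde
Product: 12 (S)-4,6-bis(benzyloxy)-2-{4-[(4-methoxybenzyl)oxy]benzyl}-2-(Bn4K-8-yl)benzofuran-3(2H)-one
Conditions: aminoindanol-derived N-mesityl triazolium chloride (20 mol%), DBU (20 mol%), 1,4-dioxane, 80 °C, Ar
Reagents that add atoms: none
Why: The carbene adds to the aldehyde and proton transfer gives the Breslow intermediate, whose nucleophilic carbon bonds to the oxygen-bearing alkene carbon while its O–H proton passes to the β-carbon in a concerted but asynchronous transition state, after which the carbene is expelled and the ketone is formed. The closest known reaction type is the enantioselective NHC-catalysed intramolecular hydroacylation of 2-(1-arylvinyloxy)benzaldehydes to 2,2-disubstituted benzofuran-3(2H)-ones, applied here to a β-aryl trisubstituted enol ether. The ring O1–C2–C3–C3a–C7a closes in the 5-exo-trig mode. The quaternary centre C2 is set by the chiral triazolium scaffold, which shields one face of the single (Z)-alkene isomer. The step needs regioselectivity (C–C bond to the α-carbon, hydrogen to the β-carbon), secured by the five-membered tether and the enol ether polarisation, which the electron-rich flavonol ring on C2 reinforces. It also needs chemoselectivity over intermolecular benzoin coupling, which the two ortho substituents of the aldehyde should suppress.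

Step 9
Reactants: 12 (S)-4,6-bis(benzyloxy)-2-{4-[(4-methoxybenzyl)oxy]benzyl}-2-(Bn4K-8-yl)benzofuran-3(2H)-one
Product: 16 (R)-4,6-bis(benzyloxy)-2-(4-hydroxybenzoyl)-2-(Bn4K-8-yl)benzofuran-3(2H)-one, via free phenol 13 (not isolated), via quinone methide 14 (not isolated), via benzylic carbinol 15 (not isolated)
Conditions: DDQ (3.5 equiv), CH2Cl2/1,4-dioxane/H2O (5:5:1), rt
Reagents that add atoms: water, O
Why: DDQ should first cleave the aryl PMB ether oxidatively, then dehydrogenate the freed 4-alkylphenol to a p-quinone methide (no β-hydrogen allows tautomerisation) that adds water, and a second dehydrogenation of the p-hydroxybenzylic alcohol gives the aryl ketone, while the benzyl ethers are inert to DDQ and the quaternary C2 cannot epimerise (the descriptor changes to R only through CIP priorities).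

Step 10
Reactants: 16 (R)-4,6-bis(benzyloxy)-2-(4-hydroxybenzoyl)-2-(Bn4K-8-yl)benzofuran-3(2H)-one
Product: 18 CNP0283000.1 (spiro carbon S; hemiketal carbon R), via open-chain hexahydroxy ketone 17 (not isolated)
Conditions: H2 (1 atm), 10% Pd/C, THF/MeOH, rt
Reagents that add atoms: none
Why: Catalytic hydrogenolysis cleaves all six aryl benzyl ethers and the freed 7-OH adds to the neighbouring aryl ketone in a 5-exo-trig closure, the hemiketal carbon equilibrating to the (R) form whose OH is hydrogen-bonded to the C3 carbonyl, while C2 is untouched.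

**Compound list**

1 | kaempferol | O=c1c(O)c(-c2ccc(O)cc2)oc2cc(O)cc(O)c12 | starting material
2 | 3,5,7-tris(benzyloxy)-2-[4-(benzyloxy)phenyl]-4H-chromen-4-one | O=c1c(OCc2ccccc2)c(-c2ccc(OCc3ccccc3)cc2)oc2cc(OCc3ccccc3)cc(OCc3ccccc3)c12 | intermediate
3 | 3,5,7-tris(benzyloxy)-2-[4-(benzyloxy)phenyl]-8-iodo-4H-chromen-4-one | O=c1c(OCc2ccccc2)c(-c2ccc(OCc3ccccc3)cc2)oc2c(I)c(OCc3ccccc3)cc(OCc3ccccc3)c12 | intermediate
4 | ethynyltrimethylsilane | C#C[Si](C)(C)C | starting material
5 | 3,5,7-tris(benzyloxy)-2-[4-(benzyloxy)phenyl]-8-[(trimethylsilyl)ethynyl]-4H-chromen-4-one | O=c1c(OCc2ccccc2)c(-c2ccc(OCc3ccccc3)cc2)oc2c(C#C[Si](C)(C)C)c(OCc3ccccc3)cc(OCc3ccccc3)c12 | intermediate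
6 | 3,5,7-tris(benzyloxy)-2-[4-(benzyloxy)phenyl]-8-(bromoethynyl)-4H-chromen-4-one | O=c1c(OCc2ccccc2)c(-c2ccc(OCc3ccccc3)cc2)oc2c(C#CBr)c(OCc3ccccc3)cc(OCc3ccccc3)c12 | intermediate
7 | 2,4,6-trihydroxybenzaldehyde | O=Cc1c(O)cc(O)cc1O | starting material
8 | 2,4-bis(benzyloxy)-6-hydroxybenzaldehyde | O=Cc1c(O)cc(OCc2ccccc2)cc1OCc1ccccc1 | intermediate
9 | (Z)-2,4-bis(benzyloxy)-6-{[2-bromo-1-(Bn4K-8-yl)vinyl]oxy}benzaldehyde | O=Cc1c(OCc2ccccc2)cc(OCc2ccccc2)cc1O/C(=C\Br)c1c(OCc2ccccc2)cc(OCc2ccccc2)c2c(=O)c(OCc3ccccc3)c(-c3ccc(OCc4ccccc4)cc3)oc12 | intermediate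
10 | {4-[(4-methoxybenzyl)oxy]phenyl}boronic acid | OB(O)c1ccc(OCc2ccc(OC)cc2)cc1 | starting material
11 | (Z)-2,4-bis(benzyloxy)-6-{[2-{4-[(4-methoxybenzyl)oxy]phenyl}-1-(Bn4K-8-yl)vinyl]oxy}benzaldehyde | O=Cc1c(OCc2ccccc2)cc(OCc2ccccc2)cc1O/C(=C\c1ccc(OCc2ccc(OC)cc2)cc1)c1c(OCc2ccccc2)cc(OCc2ccccc2)c2c(=O)c(OCc3ccccc3)c(-c3ccc(OCc4ccccc4)cc3)oc12 | intermediate
12 | (S)-4,6-bis(benzyloxy)-2-{4-[(4-methoxybenzyl)oxy]benzyl}-2-(Bn4K-8-yl)benzofuran-3(2H)-one | O=C1c2c(OCc3ccccc3)cc(OCc3ccccc3)cc2O[C@@]1(Cc1ccc(OCc2ccc(OC)cc2)cc1)c1c(OCc2ccccc2)cc(OCc2ccccc2)c2c(=O)c(OCc3ccccc3)c(-c3ccc(OCc4ccccc4)cc3)oc12 | intermediate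
13 | (S)-4,6-bis(benzyloxy)-2-(4-hydroxybenzyl)-2-(Bn4K-8-yl)benzofuran-3(2H)-one | O=C1c2c(OCc3ccccc3)cc(OCc3ccccc3)cc2O[C@@]1(Cc1ccc(O)cc1)c1c(OCc2ccccc2)cc(OCc2ccccc2)c2c(=O)c(OCc3ccccc3)c(-c3ccc(OCc4ccccc4)cc3)oc12 | intermediate
14 | (S)-4,6-bis(benzyloxy)-2-[(4-oxocyclohexa-2,5-dien-1-ylidene)methyl]-2-(Bn4K-8-yl)benzofuran-3(2H)-one | O=C1c2c(OCc3ccccc3)cc(OCc3ccccc3)cc2O[C@@]1(C=C1C=CC(=O)C=C1)c1c(OCc2ccccc2)cc(OCc2ccccc2)c2c(=O)c(OCc3ccccc3)c(-c3ccc(OCc4ccccc4)cc3)oc12 | intermediate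
15 | (2R)-4,6-bis(benzyloxy)-2-[hydroxy(4-hydroxyphenyl)methyl]-2-(Bn4K-8-yl)benzofuran-3(2H)-one, both carbinol epimers | O=C1c2c(OCc3ccccc3)cc(OCc3ccccc3)cc2O[C@@]1(C(O)c1ccc(O)cc1)c1c(OCc2ccccc2)cc(OCc2ccccc2)c2c(=O)c(OCc3ccccc3)c(-c3ccc(OCc4ccccc4)cc3)oc12 | intermediate
16 | (R)-4,6-bis(benzyloxy)-2-(4-hydroxybenzoyl)-2-(Bn4K-8-yl)benzofuran-3(2H)-one | O=C1c2c(OCc3ccccc3)cc(OCc3ccccc3)cc2O[C@@]1(C(=O)c1ccc(O)cc1)c1c(OCc2ccccc2)cc(OCc2ccccc2)c2c(=O)c(OCc3ccccc3)c(-c3ccc(OCc4ccccc4)cc3)oc12 | intermediate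
17 | (R)-4,6-dihydroxy-2-(4-hydroxybenzoyl)-2-(kaempferol-8-yl)benzofuran-3(2H)-one (open-chain keto form) | O=C1c2c(O)cc(O)cc2O[C@@]1(C(=O)c1ccc(O)cc1)c1c(O)cc(O)c2c(=O)c(O)c(-c3ccc(O)cc3)oc12 | intermediate
18 | CNP0283000.1: spiro hemiketal with (S) spiro carbon and (R) hemiketal carbon, 4,6-dihydroxybenzofuran-3-one spiro-fused at C2 to a 2-hydroxy-2-(4-hydroxyphenyl)-2,3-dihydrofuran ring annulated on C7–C8 of kaempferol | O=C1c2c(O)cc(O)cc2O[C@@]12c1c(cc(O)c3c(=O)c(O)c(-c4ccc(O)cc4)oc13)O[C@]2(O)c1ccc(O)cc1 | target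

**Totals and risks**

Total step count: 10. Longest linear sequence: 9 steps (1 → 2 → 3 → 5 → 6 → 9 → 11 → 12 → 16 → 18).

Step 8 is the most likely to fail. The Breslow intermediate may engage the hindered, styrene-conjugated trisubstituted alkene only slowly, since the di-ortho-substituted aldehyde also slows carbene addition, and a bulky chiral carbene may discriminate the two alkene faces poorly. The fallback separates ring closure from stereocontrol. It sets out from 11, which is cyclised with a small achiral N-mesityl pyrrolidine-fused triazolium carbene at 100 °C to the racemate. The enantiomers are separated by preparative chiral SFC on a polysaccharide phase, the configuration is assigned by X-ray or VCD, and the antipode (R)-4,6-bis(benzyloxy)-2-{4-[(4-methoxybenzyl)oxy]benzyl}-2-(Bn4K-8-yl)benzofuran-3(2H)-one F1 is discarded. The route is rejoined at 12.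

Step 9 is the second risk. Four oxidative events run in one pot, so PMB removal may be incomplete, the sequence may stall after the first dehydrogenation, or excess quinone may start to oxidise benzyl ethers. The fallback separates the events and changes reagents. It sets out from 12: TFA/anisole in CH2Cl2 at 0 °C removes the PMB group without oxidant and phenol 13 is isolated. One equivalent of DDQ in NaHCO3-buffered aqueous dioxane performs only the first dehydrogenation and carbinol 15 is isolated. Activated MnO2 in CH2Cl2 then oxidises the p-hydroxybenzylic alcohol, and the route is rejoined at 16.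

Step 6 is the third risk. The weakly nucleophilic, hydrogen-bonded salicylaldehyde phenoxide may add sluggishly to the bromoalkyne, with halophilic attack at bromine or capture of the vinyl anion by the formyl group competing. The fallback builds the same enol ether from a ketone and sets out from iodide 3:
- Stille coupling with tributyl(1-ethoxyvinyl)stannane (Pd(PPh3)4, toluene, 100 °C) gives 3,5,7-tris(benzyloxy)-2-[4-(benzyloxy)phenyl]-8-(1-ethoxyvinyl)-4H-chromen-4-one F2.
- Hydrolysis with aqueous HCl gives the methyl ketone 8-acetyl-3,5,7-tris(benzyloxy)-2-[4-(benzyloxy)phenyl]-4H-chromen-4-one F3.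
- Pd-catalysed α-arylation with 1-bromo-4-[(4-methoxybenzyl)oxy]benzene (Pd2(dba)3, XPhos, K3PO4, toluene, 80 °C) gives the deoxybenzoin 3,5,7-tris(benzyloxy)-2-[4-(benzyloxy)phenyl]-8-({4-[(4-methoxybenzyl)oxy]phenyl}acetyl)-4H-chromen-4-one F4.
- KHMDS in THF at −78 °C followed by PhNTf2 traps the Z-enolate as (Z)-2-{4-[(4-methoxybenzyl)oxy]phenyl}-1-(Bn4K-8-yl)vinyl trifluoromethanesulfonate F5.
- Pd-catalysed C–O coupling of the enol triflate with phenol 8 (Pd2(dba)3, t-BuXPhos, K3PO4, toluene, 90 °C) rejoins the route at 11, bypassing 4, 5, 6, 9 and 10.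

Further compounds
F1 | step 8 | (R)-4,6-bis(benzyloxy)-2-{4-[(4-methoxybenzyl)oxy]benzyl}-2-(Bn4K-8-yl)benzofuran-3(2H)-one | O=C1c2c(OCc3ccccc3)cc(OCc3ccccc3)cc2O[C@]1(Cc1ccc(OCc2ccc(OC)cc2)cc1)c1c(OCc2ccccc2)cc(OCc2ccccc2)c2c(=O)c(OCc3ccccc3)c(-c3ccc(OCc4ccccc4)cc3)oc12
F2 | step 6 | 3,5,7-tris(benzyloxy)-2-[4-(benzyloxy)phenyl]-8-(1-ethoxyvinyl)-4H-chromen-4-one | O=c1c(OCc2ccccc2)c(-c2ccc(OCc3ccccc3)cc2)oc2c(C(=C)OCC)c(OCc3ccccc3)cc(OCc3ccccc3)c12
F3 | step 6 | 8-acetyl-3,5,7-tris(benzyloxy)-2-[4-(benzyloxy)phenyl]-4H-chromen-4-one | O=c1c(OCc2ccccc2)c(-c2ccc(OCc3ccccc3)cc2)oc2c(C(C)=O)c(OCc3ccccc3)cc(OCc3ccccc3)c12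
F4 | step 6 | 3,5,7-tris(benzyloxy)-2-[4-(benzyloxy)phenyl]-8-({4-[(4-methoxybenzyl)oxy]phenyl}acetyl)-4H-chromen-4-one | O=c1c(OCc2ccccc2)c(-c2ccc(OCc3ccccc3)cc2)oc2c(C(=O)Cc3ccc(OCc4ccc(OC)cc4)cc3)c(OCc3ccccc3)cc(OCc3ccccc3)c12
F5 | step 6 | (Z)-2-{4-[(4-methoxybenzyl)oxy]phenyl}-1-(Bn4K-8-yl)vinyl trifluoromethanesulfonate | FC(F)(F)S(=O)(=O)O/C(=C\c1ccc(OCc2ccc(OC)cc2)cc1)c1c(OCc2ccccc2)cc(OCc2ccccc2)c2c(=O)c(OCc3ccccc3)c(-c3ccc(OCc4ccccc4)cc3)oc12
F0 | step 9 | none | none
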